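**Retrosynthetic overview**
- The aryl ether at C11 is cut back to isofraxidin and a C11 primary alcohol (Mitsunobu); the C3 acetate is put on last.
- C8=CH2 comes from a C8 ketone; the C9–C11 bond comes from formaldehyde trapping of the C8–C9 enolate that is released when Li/NH3 cleaves the C9–C1 bond of a cyclopropyl ketone.
- Key disconnection: C10 is bonded to C1, and C3 carries oxygen two carbons further along ring A (C1–C2–C3). This is the carbene carbon and the carbinol of a 6-en-1-yn-3-ol closing onto the ring B alkene C9=C10, so ring A and a C1–C9–C10 cyclopropane are formed together by PtCl2 cycloisomerization.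
- The enynol comes from an Ireland–Claisen rearrangement (C4–C5 bond, gem-dimethyl C4, C5 configuration by chirality transfer from a CBS-derived allylic alcohol), then reduction, oxidation and acetylide addition.
- Ring order: ring B is present in the purchased ketal ketone; ring A and the cyclopropane form in one step; the cyclopropane is then opened to leave the cis-decalin.

Key step: step 9

Remark: drimane numbering is used (ring A = C1–C5 and C10, ring B = C5–C10, C11 = CH2O on C9, C12 = CH2 on C8). Read from the SMILES, the target is (3S,5R,9R,10R): the decalin is cis-fused (H5 cis to the C10 methyl), the C9 CH2OAr arm is cis and the C3 acetate trans to that methyl.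

Step 1
Reactants: 1 1,4-dioxaspiro[4.5]decan-6-one
Product: 2 (±)-7-methyl-1,4-dioxaspiro[4.5]decan-6-one
Conditions: LiN(iPr)2, THF, −78 °C; MeI, −78 → 0 °C
Reagents that add atoms: iodomethane, CI
Why: Only C7 is enolizable (the other α-carbon is the ketal carbon), so enolate C-methylation can give only the 7-methyl ketone; its new centre is racemic and disappears in step 2.

Step 2
Reactants: 2 (±)-7-methyl-1,4-dioxaspiro[4.5]decan-6-one
Product: 3 7-methyl-1,4-dioxaspiro[4.5]dec-7-en-6-one
Conditions: IBX, DMSO, 70 °C
Reagents that add atoms: none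
Why: IBX dehydrogenation through the only possible enol (towards C7) should give the conjugated endocyclic 2-methyl enone, and the ketal tolerates these conditions.

Step 3
Reactants: 3 7-methyl-1,4-dioxaspiro[4.5]dec-7-en-6-one
Product: 4 (6R)-7-methyl-1,4-dioxaspiro[4.5]dec-7-en-6-ol
Conditions: (R)-Me-CBS (20 mol %), BH3·SMe2, THF, −20 °C; MeOH
Reagents that add atoms: none
Why: CBS reduction: the oxazaborolidine–borane complex should bind the carbonyl lone pair away from the in-plane 2-methylvinyl arm (taken as the larger group, as in 2-substituted cyclohexenones) and deliver hydride 1,2 to one face, which with the (R)-catalyst gives the (6R)-alcohol.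

Step 4
Reactants: 4 (6R)-7-methyl-1,4-dioxaspiro[4.5]dec-7-en-6-ol; 5 isobutyryl chloride
Product: 6 (6R)-7-methyl-1,4-dioxaspiro[4.5]dec-7-en-6-yl 2-methylpropanoate
Conditions: Et3N, DMAP (cat.), CH2Cl2, 0 °C → rt
Reagents that add atoms: isobutyryl chloride (5), CC(C)C(Cl)=O
Why: DMAP-catalysed acylation of the secondary allylic alcohol (nucleophilic acyl substitution) proceeds with retention at C6.

Step 5
Reactants: 6 (6R)-7-methyl-1,4-dioxaspiro[4.5]dec-7-en-6-yl 2-methylpropanoate
Product: 9 2-methyl-2-[(8R)-7-methyl-1,4-dioxaspiro[4.5]dec-6-en-8-yl]propanoic acid, via silyl ketene acetal 7 (not isolated), via trimethylsilyl ester 8 (not isolated)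
Conditions: LiN(iPr)2, THF, −78 °C; TMSCl, Et3N, −78 → 60 °C; 1 M NaOH, then NaH2PO4 to pH 5
Reagents that add atoms: none
Why: Ireland–Claisen rearrangement: the isobutyrate enolate (no E/Z question) is silylated and the [3,3]-shift forms the C4–C5 bond on the ring face that carried the ester oxygen, so the carbinol configuration is transferred to C5 while the alkene moves to C9=C10 and the gem-dimethyl carbon C4 is created.

Step 6
Reactants: 9 2-methyl-2-[(8R)-7-methyl-1,4-dioxaspiro[4.5]dec-6-en-8-yl]propanoic acid
Product: 10 2-methyl-2-[(8R)-7-methyl-1,4-dioxaspiro[4.5]dec-6-en-8-yl]propan-1-ol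
Conditions: LiAlH4, THF, 0 °C → reflux
Reagents that add atoms: none
Why: Hydride reduction of the hindered α-quaternary acid gives the neopentyl alcohol; ketal and trisubstituted alkene are inert and no stereocentre is touched.

Step 7
Reactants: 10 2-methyl-2-[(8R)-7-methyl-1,4-dioxaspiro[4.5]dec-6-en-8-yl]propan-1-ol
Product: 11 2-methyl-2-[(8R)-7-methyl-1,4-dioxaspiro[4.5]dec-6-en-8-yl]propanal
Conditions: Dess–Martin periodinane, NaHCO3, CH2Cl2, rt
Reagents that add atoms: none
Why: Buffered Dess–Martin oxidation gives the non-enolizable α-quaternary aldehyde without loss of the acid-sensitive ketal.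

Step 8
Reactants: 11 2-methyl-2-[(8R)-7-methyl-1,4-dioxaspiro[4.5]dec-6-en-8-yl]propanal
Product: 12 (3R)-4-methyl-4-[(8R)-7-methyl-1,4-dioxaspiro[4.5]dec-6-en-8-yl]pent-1-yn-3-ol (ring B enynol; the (3S)-epimer forms alongside and is used as well)
Conditions: HC≡CMgBr, THF, 0 °C → rt; aq. NH4Cl
Reagents that add atoms: ethynylmagnesium bromide, C#C[Mg]Br
Why: Grignard 1,2-addition of the acetylide to the neopentyl aldehyde gives the propargylic alcohol; no facial control is needed because C3 becomes a carbonyl carbon in step 9.

Step 9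
Reactants: 12 ring B enynol (both C3 epimers)
Product: 13 tricyclic 3-ketone (ring A fused to the C1–C9–C10 cyclopropane; C8 ethylene ketal; H5 cis to 10-CH3)
Conditions: PtCl2 (5 mol %), toluene, 80 °C
Reagents that add atoms: none
Why: Proposed new method: PtCl2 (divalent platinum) π-activates the terminal alkyne and the C9=C10 alkene attacks its terminal carbon C1 in the 6-endo-dig sense, giving a cyclopropyl platinum carbene centred on C2 in which C1–C10 closes ring A and C1–C9 closes the cyclopropane; a 1,2-hydride shift from the carbinol carbon C3 to C2 and loss of platinum then release the C3 ketone, so both C3 epimers of 12 converge. The closest known reaction type is the cycloisomerization of 5-en-1-yn-3-ols to bicyclo[3.1.0]hexan-3-ones with PtCl2 or monovalent gold; here the tether is one carbon longer, so the ketone ring is six-membered. Ring A closes 6-endo-dig at the alkyne, and the three-membered ring closes by the carbene-like C1 adding to both alkene carbons. C10, C1 and C9 are set together by C5: the chain hangs from C5 and reaches only the alkene face syn to C4, so the C10 methyl ends cis to H5 and the cyclopropane is cis-fused to both six-membered rings. The step needs endo closure over 5-exo closure and hydride shift over skeletal rearrangement. The free propargylic hydroxyl (which lets the C2 carbene collapse to the ketone) and the gem-dimethyl group at C4 (which folds the chain over ring B) are what should secure this.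

Step 10
Reactants: 13 tricyclic 3-ketone
Product: 14 tricyclic 3-alcohol (C8 ketal kept; 3-OH on the concave face, trans to H5 and 10-CH3)
Conditions: NaBH4, MeOH, 0 °C → rt
Reagents that add atoms: none
Why: Hydride reduction from the open convex face of ring A (the concave face lies inside the fold of the cis-fused tricycle and is screened by ring B and the C8 ketal) should put the C3 hydroxyl on the concave face, trans to H5 and the C10 methyl as in the target.

Step 11
Reactants: 14 tricyclic 3-alcohol
Product: 15 3-hydroxy cyclopropyl ketone (C8 ketone next to the C1–C9–C10 cyclopropane)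
Conditions: 1 M HCl, THF, 0 °C → rt
Reagents that add atoms: water, O
Why: Acid-catalysed ketal hydrolysis unmasks the C8 ketone under conditions too mild to open the cyclopropane or ionise C3.

Step 12
Reactants: 15 3-hydroxy cyclopropyl ketone
Product: 17 (3S,5R,9R,10R)-3,11-dihydroxy-12-nor-5,10-cis-driman-8-one, via dilithium enolate 16 (not isolated)
Conditions: Li, NH3(l)/THF, −78 → −33 °C; isoprene; NH3 evaporated; CH2O (g, cracked paraformaldehyde), THF, −78 °C; aq. NH4Cl
Reagents that add atoms: formaldehyde, C=O
Why: Dissolving-metal cleavage of the cyclopropyl ketone should break C9–C1 (the bond outside both six-membered rings, best aligned with the carbonyl π system) and give the C8–C9 lithium enolate regiospecifically, the C3 hydroxyl supplying the proton for C1; aldol addition of monomeric formaldehyde should then occur at C9 on the convex face of the cis-decalin (the face of H5 and the C10 methyl, anti to the ring A methylene C1 that sits axial on ring B), so the CH2OH group ends cis to the C10 methyl.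

Step 13
Reactants: 17 keto diol
Product: 18 (3S,5R,9R,10R)-5,10-cis-drim-8(12)-ene-3,11-diol
Conditions: Zn, CH2Br2, TiCl4, THF/CH2Cl2, 0 °C → rt
Reagents that add atoms: dibromomethane, BrCBr
Why: Takai–Lombardo methylenation with the non-basic zinc–titanium methylene reagent converts the hindered C8 ketone into the exocyclic alkene without enolization, so C9 should not epimerize and the β-hydroxy ketone should neither dehydrate nor undergo retro-aldol cleavage; the hydroxyls are only metalated and return on work-up.

Step 14
Reactants: 18 ene diol; 19 isofraxidin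
Product: 20 7-{[(3S,5R,9R,10R)-3-hydroxy-5,10-cis-drim-8(12)-en-11-yl]oxy}-6,8-dimethoxycoumarin
Conditions: PPh3, DIAD, THF, 0 °C → rt
Reagents that add atoms: isofraxidin (19), COc1cc2ccc(=O)oc2c(OC)c1O
Why: Mitsunobu etherification: the acidic 7-hydroxyl of isofraxidin displaces the activated primary C11 oxygen by SN2, while the neopentyl-type secondary C3 hydroxyl next to the gem-dimethyl carbon does not react; no stereocentre is involved.

Step 15
Reactants: 20 ether alcohol
Product: 21 target, 7-{[(3S,5R,9R,10R)-3-acetoxy-5,10-cis-drim-8(12)-en-11-yl]oxy}-6,8-dimethoxycoumarin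
Conditions: Ac2O, DMAP, pyridine, CH2Cl2, rt
Reagents that add atoms: acetic anhydride, CC(=O)OC(C)=O
Why: DMAP-catalysed acetylation of the remaining hindered secondary hydroxyl gives the C3 acetate with retention; lactone, aryl ether and exocyclic alkene are stable.

**Compound list**
1 | 1,4-dioxaspiro[4.5]decan-6-one | O=C1CCCCC12OCCO2 | starting material
2 | (±)-7-methyl-1,4-dioxaspiro[4.5]decan-6-one | O=C1C(C)CCCC12OCCO2 | intermediate
3 | 7-methyl-1,4-dioxaspiro[4.5]dec-7-en-6-one | O=C1C(C)=CCCC12OCCO2 | intermediate
4 | (6R)-7-methyl-1,4-dioxaspiro[4.5]dec-7-en-6-ol | O[C@@H]1C(C)=CCCC12OCCO2 | intermediate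
5 | isobutyryl chloride | CC(C)C(Cl)=O | starting material
6 | (6R)-7-methyl-1,4-dioxaspiro[4.5]dec-7-en-6-yl 2-methylpropanoate | CC(C)C(=O)O[C@@H]1C(C)=CCCC12OCCO2 | intermediate
7 | trimethylsilyl ketene acetal of 6 | CC(C)=C(O[Si](C)(C)C)O[C@@H]1C(C)=CCCC12OCCO2 | intermediate (not isolated)
8 | trimethylsilyl 2-methyl-2-[(8R)-7-methyl-1,4-dioxaspiro[4.5]dec-6-en-8-yl]propanoate | C[Si](C)(C)OC(=O)C(C)(C)[C@@H]1CCC2(OCCO2)C=C1C | intermediate (not isolated)
9 | 2-methyl-2-[(8R)-7-methyl-1,4-dioxaspiro[4.5]dec-6-en-8-yl]propanoic acid | OC(=O)C(C)(C)[C@@H]1CCC2(OCCO2)C=C1C | intermediate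
10 | 2-methyl-2-[(8R)-7-methyl-1,4-dioxaspiro[4.5]dec-6-en-8-yl]propan-1-ol | OCC(C)(C)[C@@H]1CCC2(OCCO2)C=C1C | intermediate
11 | 2-methyl-2-[(8R)-7-methyl-1,4-dioxaspiro[4.5]dec-6-en-8-yl]propanal | O=CC(C)(C)[C@@H]1CCC2(OCCO2)C=C1C | intermediate
12 | (3R)-4-methyl-4-[(8R)-7-methyl-1,4-dioxaspiro[4.5]dec-6-en-8-yl]pent-1-yn-3-ol, ring B enynol with 8,8-ethylenedioxy ketal (drawn epimer; the (3S)-epimer accompanies it) | C#C[C@@H](O)C(C)(C)[C@@H]1CCC2(OCCO2)C=C1C | intermediate
13 | tricyclic 3-ketone: 4,4,10-trimethyl ring A ketone fused to the C1–C9–C10 cyclopropane, C8 ethylene ketal, H5 cis to 10-CH3, H1 and H9 on the 10-CH3 face | O=C1C[C@H]2[C@H]3C4(OCCO4)CC[C@H]([C@@]23C)C1(C)C | intermediate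
14 | tricyclic 3-alcohol of 13, OH on the concave face (trans to H5 and 10-CH3) | O[C@H]1C[C@H]2[C@H]3C4(OCCO4)CC[C@H]([C@@]23C)C1(C)C | intermediate
15 | 3-hydroxy cyclopropyl ketone (C8 ketone, C1–C9–C10 cyclopropane) | O[C@H]1C[C@H]2[C@H]3C(=O)CC[C@H]([C@@]23C)C1(C)C | intermediate
16 | dilithium C8–C9 enolate / C3 alkoxide of the cis-decalin | [Li+].[Li+].[O-]C1=C[C@]2(C)CC[C@H]([O-])C(C)(C)[C@@H]2CC1 | intermediate (not isolated)
17 | (3S,5R,9R,10R)-3,11-dihydroxy-12-nor-5,10-cis-driman-8-one | O=C1CC[C@H]2C(C)(C)[C@@H](O)CC[C@@]2(C)[C@@H]1CO | intermediate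
18 | (3S,5R,9R,10R)-5,10-cis-drim-8(12)-ene-3,11-diol | C=C1CC[C@H]2C(C)(C)[C@@H](O)CC[C@@]2(C)[C@@H]1CO | intermediate
19 | isofraxidin (7-hydroxy-6,8-dimethoxycoumarin) | COc1cc2ccc(=O)oc2c(OC)c1O | starting material
20 | 7-{[(3S,5R,9R,10R)-3-hydroxy-5,10-cis-drim-8(12)-en-11-yl]oxy}-6,8-dimethoxycoumarin | C=C1CC[C@H]2C(C)(C)[C@@H](O)CC[C@@]2(C)[C@@H]1COc1c(OC)cc2ccc(=O)oc2c1OC | intermediate
21 | 7-{[(3S,5R,9R,10R)-3-acetoxy-5,10-cis-drim-8(12)-en-11-yl]oxy}-6,8-dimethoxycoumarin | C=C1CC[C@H]2C(C)(C)[C@@H](OC(C)=O)CC[C@@]2(C)[C@@H]1COc1c(OC)cc2ccc(=O)oc2c1OC | target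

Total step count: 15. Longest linear sequence: 15 steps (1 to 21; 5 and 19 are used as purchased).

**Steps most likely to fail**

Step 9 (proposed new method). The enyne may close 5-exo and rearrange to dienes, the propargylic alcohol may rearrange to an enal, or the Lewis-acidic metal may ionise the allylic ketal, instead of 6-endo cyclopropanation with hydride shift. The fallback uses an intramolecular diazoalkane cycloaddition; it sets out from 12 and comes back at 13.
- 12 is silylated (TBSOTf, 2,6-lutidine) to silyl ether F1.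
- Hydroboration of the terminal alkyne with dicyclohexylborane and buffered NaBO3 oxidation gives aldehyde F2.
- Tosylhydrazine gives tosylhydrazone F3.
- Heating its sodium salt (NaH, toluene, 110 °C, aprotic Bamford–Stevens conditions) liberates diazoalkane F4, which adds across C9=C10 on the face the tether can reach to give 1-pyrazoline F5.
- Loss of N2 (heat or 350 nm light) gives cyclopropane silyl ether F6.
- TBAF gives tricyclic alcohol F7 (C3 epimers), and Dess–Martin oxidation gives 13.

Step 12. The hindered enolate may be captured inefficiently by gaseous formaldehyde, may lose its regiochemical integrity by proton exchange while ammonia is removed, or may add with low face selectivity. The fallback separates reduction from C–C bond formation; it sets out from 15 and comes back at 17. The same Li/NH3 cleavage is run, but 16 is quenched with TMSCl/Et3N to the isolable bis(trimethylsilyl) enol ether F8. F8 then undergoes a Mukaiyama-type hydroxymethylation with aqueous formaldehyde and catalytic Sc(OTf)3 in THF, the silyl groups being lost in the aqueous medium, to give 17.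

Step 3. Enantioface discrimination may be low or reversed because the ketal-bearing α′-carbon is also bulky. The fallback is a classical resolution; it sets out from 3 and comes back at 4. Luche reduction (NaBH4, CeCl3, MeOH) gives racemic alcohol F9. Esterification with (S)-O-methylmandelic acid (DCC, DMAP) gives the diastereomeric esters (6R)-mandelate F10 and (6S)-mandelate F11, which are separated by chromatography or crystallization. Saponification of F10 (LiOH, THF/H2O) gives 4.

Further compounds
F1 | step 9 | tert-butyldimethylsilyl ether of 12 | C#C[C@@H](O[Si](C)(C)C(C)(C)C)C(C)(C)[C@@H]1CCC2(OCCO2)C=C1C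
F2 | step 9 | 3-silyloxy aldehyde from alkyne hydration of F1 | O=CC[C@@H](O[Si](C)(C)C(C)(C)C)C(C)(C)[C@@H]1CCC2(OCCO2)C=C1C
F3 | step 9 | tosylhydrazone of F2 | Cc1ccc(cc1)S(=O)(=O)NN=CC[C@@H](O[Si](C)(C)C(C)(C)C)C(C)(C)[C@@H]1CCC2(OCCO2)C=C1C
F4 | step 9 | diazoalkane from F3 | [N-]=[N+]=CC[C@@H](O[Si](C)(C)C(C)(C)C)C(C)(C)[C@@H]1CCC2(OCCO2)C=C1C
F5 | step 9 | fused 1-pyrazoline (C1–N=N–C9, C1–C10 bond) | CC(C)(C)[Si](C)(C)O[C@@H]1C[C@H]2N=N[C@H]3C4(OCCO4)CC[C@H]([C@@]23C)C1(C)C
F6 | step 9 | tricyclic cyclopropane 3-silyl ether | CC(C)(C)[Si](C)(C)O[C@@H]1C[C@H]2[C@H]3C4(OCCO4)CC[C@H]([C@@]23C)C1(C)C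
F7 | step 9 | tricyclic 3-alcohol, 3-epimer of 14 (from the drawn epimer of 12) | O[C@@H]1C[C@H]2[C@H]3C4(OCCO4)CC[C@H]([C@@]23C)C1(C)C
F8 | step 12 | C8 trimethylsilyl enol ether / C3 trimethylsilyl ether of the cis-decalin | C[Si](C)(C)OC1=C[C@]2(C)CC[C@H](O[Si](C)(C)C)C(C)(C)[C@@H]2CC1
F9 | step 3 | racemic 7-methyl-1,4-dioxaspiro[4.5]dec-7-en-6-ol | OC1C(C)=CCCC12OCCO2
F10 | step 3 | (S)-O-methylmandelate of the (6R)-alcohol | CO[C@H](C(=O)O[C@@H]1C(C)=CCCC12OCCO2)c1ccccc1
F11 | step 3 | (S)-O-methylmandelate of the (6S)-alcohol | CO[C@H](C(=O)O[C@H]1C(C)=CCCC12OCCO2)c1ccccc1
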